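**Retrosynthetic overview**
- Feature: in ring A the three oxygen-bearing carbons C8a (O1), C5 and C7 all lie ortho or para to C4a, which carries the C4 carbonyl. Ring A is therefore taken from a 2,4,6-trifluorobenzoyl unit and each of its C–O bonds is made by SNAr on a C–F bond.
- Target ⇐ O3' debenzylation ⇐ sulfation of O3, O7 and O4' (O5 stays free, chelated to C4=O) ⇐ acid removal of four PMB ethers ⇐ double SNAr of a PMB alkoxide at C5–F and C7–F.
- 5,7-Difluoroflavone ⇐ enolate of a ring B α-(PMB-oxy) ketone + 2,4,6-trifluorobenzoyl chloride: C3–C4 by C-acylation, then O1–C8a by intramolecular SNAr.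
- Ketone ⇐ aryllithium (2-(benzyloxy)phenol: para-bromination, PMB ether, Br–Li exchange) + PMB-oxyacetic Weinreb amide.
- Ring order: rings A and B are bought as benzene rings; ring C (the pyranone) is the only ring formed, in step 5. The target has no stereocentres.

Key step: step 5

Assumption: the target is drawn as the free tris(hydrogen sulfate). Aryl hydrogen sulfates hydrolyse on storage, so the sulfated material is carried as its tris(triethylammonium) salt and the acid form is liberated only in the last operation, cold and with immediate freeze-drying.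

Step 1
Reactants: 1 2-(benzyloxy)phenol
Product: 2 2-(benzyloxy)-4-bromophenol
Conditions: NBS, MeCN, 0 °C → rt
Reagents that add atoms: N-bromosuccinimide, O=C1CCC(=O)N1Br
Why: Electrophilic aromatic bromination, in which the free hydroxyl is the strongest activator and directs para, so C4 (para to OH, meta to OBn) should be brominated.

Step 2
Reactants: 2 2-(benzyloxy)-4-bromophenol; 3 4-methoxybenzyl chloride
Product: 4 2-(benzyloxy)-4-bromo-1-[(4-methoxybenzyl)oxy]benzene
Conditions: K2CO3, Bu4NI (cat.), DMF, 60 °C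
Reagents that add atoms: none
Why: Williamson ether synthesis, the phenoxide formed by K2CO3 being alkylated on oxygen by the reactive benzylic chloride.

Step 3
Reactants: 5 2-chloro-N-methoxy-N-methylacetamide; 6 4-methoxybenzyl alcohol
Product: 8 N-methoxy-2-[(4-methoxybenzyl)oxy]-N-methylacetamide, via sodium 4-methoxybenzyl alkoxide 7 (not isolated)
Conditions: 6, NaH, THF, 0 °C; then 5, Bu4NI (cat.), 0 °C → rt
Reagents that add atoms: none
Why: Williamson ether synthesis, the tightly ion-paired sodium alkoxide displacing the activated α-chloride by SN2 faster than it attacks the N-methoxy-N-methylamide carbonyl.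

Step 4
Reactants: 4 2-(benzyloxy)-4-bromo-1-[(4-methoxybenzyl)oxy]benzene; 8 N-methoxy-2-[(4-methoxybenzyl)oxy]-N-methylacetamide
Product: 11 1-[3-(benzyloxy)-4-[(4-methoxybenzyl)oxy]phenyl]-2-[(4-methoxybenzyl)oxy]ethan-1-one, via aryllithium 9 (not isolated), via lithium hemiaminal alkoxide 10 (not isolated)
Conditions: n-BuLi, THF, −78 °C; then 8, −78 → −20 °C; AcOH quench
Reagents that add atoms: none
Why: Bromine–lithium exchange followed by Weinreb ketone synthesis, the chelated tetrahedral adduct holding until the acidic quench so that the aryllithium adds only once.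

Step 5
Reactants: 11 1-[3-(benzyloxy)-4-[(4-methoxybenzyl)oxy]phenyl]-2-[(4-methoxybenzyl)oxy]ethan-1-one; 12 2,4,6-trifluorobenzoyl chloride
Product: 15 2-[3-(benzyloxy)-4-[(4-methoxybenzyl)oxy]phenyl]-5,7-difluoro-3-[(4-methoxybenzyl)oxy]-4H-chromen-4-one, via lithium Z-enolate 13 (not isolated), via 2-alkoxy-1,3-diketone 14 (not isolated)
Conditions: LiN(SiMe3)2 (2.1 equiv), toluene–THF, −78 °C; 12, −78 → 0 °C; then K2CO3, DMF, 70 °C
Reagents that add atoms: none
Why: LiN(SiMe3)2 converts 11 into the chelated Z lithium enolate 13 (lithium bridging the enolate and PMB-ether oxygens), which attacks 12 through carbon to form C3–C4, and the second equivalent of base at once deprotonates the 2-alkoxy-1,3-diketone 14, so that the acylation is not reversed. On warming with K2CO3 in DMF the enolate oxygen on the ring B carbonyl adds to an ortho C–F carbon of the trifluorophenyl ring, which is activated by the ortho ketone and the other two fluorines, and loss of fluoride from the Meisenheimer adduct forms O1–C8a. The closest known reaction type is the one-pot C-acylation of a ketone enolate by a 2-fluorobenzoyl chloride followed by intramolecular SNAr to chromones and flavones. Ring C closes as a six-membered ring by attack of an oxygen nucleophile on the sp2 carbon C8a (addition–elimination), and no stereocentre is created. The step needs C- over O-acylation, which the tight lithium chelate in a toluene-rich medium should favour and which acyl transfer from any enol ester to remaining enolate backs up; the ring closure needs no site control, because the two ortho fluorines are equivalent by symmetry, only the ring B side oxygen can reach one through a six-membered transition state, and nothing in the flask is nucleophilic enough to displace the C5 and C7 fluorines that remain.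

Step 6
Reactants: 15 2-[3-(benzyloxy)-4-[(4-methoxybenzyl)oxy]phenyl]-5,7-difluoro-3-[(4-methoxybenzyl)oxy]-4H-chromen-4-one; 6 4-methoxybenzyl alcohol
Product: 17 2-[3-(benzyloxy)-4-[(4-methoxybenzyl)oxy]phenyl]-3,5,7-tris[(4-methoxybenzyl)oxy]-4H-chromen-4-one, via potassium 4-methoxybenzyl alkoxide 16 (not isolated)
Conditions: 6 (3 equiv), KN(SiMe3)2 (2.5 equiv), THF, 0 °C; then 15, DMF, 0 → 60 °C
Reagents that add atoms: none
Why: Nucleophilic aromatic substitution by addition–elimination, C5–F and C7–F being ortho and para to the C4 carbonyl through C4a, with an excess of the loosely ion-paired potassium alkoxide (formed with a base whose conjugate acid, hexamethyldisilazane, is not a nucleophile) and warming to carry the slower second displacement to completion.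

Step 7
Reactants: 17 2-[3-(benzyloxy)-4-[(4-methoxybenzyl)oxy]phenyl]-3,5,7-tris[(4-methoxybenzyl)oxy]-4H-chromen-4-one
Product: 18 2-[3-(benzyloxy)-4-hydroxyphenyl]-3,5,7-trihydroxy-4H-chromen-4-one (3'-O-benzylquercetin)
Conditions: TFA (10% v/v), 1,3-dimethoxybenzene, CH2Cl2, 0 °C → rt
Reagents that add atoms: none
Why: Acidolysis of the four 4-methoxybenzyl ethers through the stabilised 4-methoxybenzyl cation, which 1,3-dimethoxybenzene traps by Friedel–Crafts alkylation before it can attack ring A, under conditions mild enough to leave the unsubstituted benzyl ether at O3' intact.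

Step 8
Reactants: 18 2-[3-(benzyloxy)-4-hydroxyphenyl]-3,5,7-trihydroxy-4H-chromen-4-one
Product: 19 3'-O-benzylquercetin 3,4',7-trisulfate tris(triethylammonium) salt
Conditions: SO3·NEt3 (4 equiv per OH to be sulfated), N,N-dimethylacetamide, 65 °C
Reagents that add atoms: sulfur trioxide–triethylamine complex, CC[N+](CC)(CC)S(=O)(=O)[O-]
Why: O-Sulfonation by the sulfur trioxide–amine complex at O3, O7 and O4', while the C5 hydroxyl, held in a six-membered hydrogen bond to the C4 carbonyl, is the least nucleophilic and should stay free, and O3' is blocked as its benzyl ether.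

Step 9
Reactants: 19 3'-O-benzylquercetin 3,4',7-trisulfate tris(triethylammonium) salt
Product: 21 quercetin 3,4',7-tris(hydrogen sulfate), via tris(triethylammonium) quercetin 3,4',7-trisulfate 20 (not isolated)
Conditions: H2 (1 atm), Pd/C, MeOH–H2O, rt; then Dowex 50W (H+ form), H2O, 0 °C, freeze-drying
Reagents that add atoms: none
Why: Catalytic hydrogenolysis cleaves the benzyl ether without touching aryl sulfate esters or the chromone, and cation exchange on a sulfonic acid resin replaces triethylammonium by protons.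

**Compound list**
1 | 2-(benzyloxy)phenol | Oc1ccccc1OCc1ccccc1 | starting material
2 | 2-(benzyloxy)-4-bromophenol | Oc1ccc(Br)cc1OCc1ccccc1 | intermediate
3 | 4-methoxybenzyl chloride | COc1ccc(CCl)cc1 | starting material
4 | 2-(benzyloxy)-4-bromo-1-[(4-methoxybenzyl)oxy]benzene | COc1ccc(COc2ccc(Br)cc2OCc2ccccc2)cc1 | intermediate
5 | 2-chloro-N-methoxy-N-methylacetamide | CON(C)C(=O)CCl | starting material
6 | 4-methoxybenzyl alcohol | COc1ccc(CO)cc1 | starting material
7 | sodium (4-methoxyphenyl)methanolate (formed in the flask) | COc1ccc(C[O-])cc1.[Na+] | intermediate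
8 | N-methoxy-2-[(4-methoxybenzyl)oxy]-N-methylacetamide | CON(C)C(=O)COCc1ccc(OC)cc1 | intermediate
9 | [3-(benzyloxy)-4-[(4-methoxybenzyl)oxy]phenyl]lithium (formed in the flask) | [Li]c1ccc(OCc2ccc(OC)cc2)c(OCc2ccccc2)c1 | intermediate
10 | lithium 1-[3-(benzyloxy)-4-[(4-methoxybenzyl)oxy]phenyl]-1-[methoxy(methyl)amino]-2-[(4-methoxybenzyl)oxy]ethan-1-olate (racemic chelated tetrahedral adduct, formed in the flask) | [Li]OC(COCc1ccc(OC)cc1)(N(C)OC)c1ccc(OCc2ccc(OC)cc2)c(OCc2ccccc2)c1 | intermediate
11 | 1-[3-(benzyloxy)-4-[(4-methoxybenzyl)oxy]phenyl]-2-[(4-methoxybenzyl)oxy]ethan-1-one | O=C(COCc1ccc(OC)cc1)c1ccc(OCc2ccc(OC)cc2)c(OCc2ccccc2)c1 | intermediate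
12 | 2,4,6-trifluorobenzoyl chloride | O=C(Cl)c1c(F)cc(F)cc1F | starting material
13 | lithium (Z)-1-[3-(benzyloxy)-4-[(4-methoxybenzyl)oxy]phenyl]-2-[(4-methoxybenzyl)oxy]ethen-1-olate (formed in the flask) | [Li]O/C(=C\OCc1ccc(OC)cc1)c1ccc(OCc2ccc(OC)cc2)c(OCc2ccccc2)c1 | intermediate
14 | 1-[3-(benzyloxy)-4-[(4-methoxybenzyl)oxy]phenyl]-2-[(4-methoxybenzyl)oxy]-3-(2,4,6-trifluorophenyl)propane-1,3-dione (held in the flask as its planar enolate; C2 configuration not defined) | O=C(c1c(F)cc(F)cc1F)C(OCc1ccc(OC)cc1)C(=O)c1ccc(OCc2ccc(OC)cc2)c(OCc2ccccc2)c1 | intermediate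
15 | 2-[3-(benzyloxy)-4-[(4-methoxybenzyl)oxy]phenyl]-5,7-difluoro-3-[(4-methoxybenzyl)oxy]-4H-chromen-4-one | O=c1c(OCc2ccc(OC)cc2)c(-c2ccc(OCc3ccc(OC)cc3)c(OCc3ccccc3)c2)oc2cc(F)cc(F)c12 | intermediate
16 | potassium (4-methoxyphenyl)methanolate (formed in the flask) | COc1ccc(C[O-])cc1.[K+] | intermediate
17 | 2-[3-(benzyloxy)-4-[(4-methoxybenzyl)oxy]phenyl]-3,5,7-tris[(4-methoxybenzyl)oxy]-4H-chromen-4-one | O=c1c(OCc2ccc(OC)cc2)c(-c2ccc(OCc3ccc(OC)cc3)c(OCc3ccccc3)c2)oc2cc(OCc3ccc(OC)cc3)cc(OCc3ccc(OC)cc3)c12 | intermediate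
18 | 2-[3-(benzyloxy)-4-hydroxyphenyl]-3,5,7-trihydroxy-4H-chromen-4-one (3'-O-benzylquercetin) | O=c1c(O)c(-c2ccc(O)c(OCc3ccccc3)c2)oc2cc(O)cc(O)c12 | intermediate
19 | 3'-O-benzylquercetin 3,4',7-trisulfate tris(triethylammonium) salt | O=c1c(OS(=O)(=O)[O-])c(-c2ccc(OS(=O)(=O)[O-])c(OCc3ccccc3)c2)oc2cc(OS(=O)(=O)[O-])cc(O)c12.CC[NH+](CC)CC.CC[NH+](CC)CC.CC[NH+](CC)CC | intermediate
20 | quercetin 3,4',7-trisulfate tris(triethylammonium) salt (formed in the flask) | O=c1c(OS(=O)(=O)[O-])c(-c2ccc(OS(=O)(=O)[O-])c(O)c2)oc2cc(OS(=O)(=O)[O-])cc(O)c12.CC[NH+](CC)CC.CC[NH+](CC)CC.CC[NH+](CC)CC | intermediate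
21 | quercetin 3,4',7-tris(hydrogen sulfate) | O=c1c(OS(=O)(=O)O)c(-c2ccc(OS(=O)(=O)O)c(O)c2)oc2cc(OS(=O)(=O)O)cc(O)c12 | target

Total step count: 9
Longest linear sequence: 8 steps (steps 1, 2, 4, 5, 6, 7, 8, 9; step 3 is the side branch)

**Steps most likely to fail**

Step 5. The acid chloride may be consumed by O-acylation of the enolate or by attack of the silylamide, so that too little diketone forms, and the ring closure may lag behind. The fallback sets out from 11 and comes back at 15 by way of 14. The enolate 13, made from 11 as in step 5, is added to 2,4,6-trifluorobenzaldehyde (THF, −78 °C), an aldol addition in which O-attack is not productive. This should give 1-[3-(benzyloxy)-4-[(4-methoxybenzyl)oxy]phenyl]-3-hydroxy-2-[(4-methoxybenzyl)oxy]-3-(2,4,6-trifluorophenyl)propan-1-one F1 as a mixture of diastereomers, both centres being erased later. Oxidation with Dess–Martin periodinane (NaHCO3, CH2Cl2) should give the diketone 14, now isolated, and K2CO3 in DMF at 70 °C should close it to 15 as in the second half of step 5.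

Step 6. The substitution may stall after the first displacement, since the first alkoxy group deactivates ring A, and the alkoxide may add at C2 and open ring C. The fallback sets out from 12 and comes back at 17; it inverts the order, so that the ring A oxygens are installed on the strongly activated benzoate before ring C is closed. Addition of 12 to one equivalent of the potassium alkoxide 16 (prepared as in step 6; THF, 0 °C) should give 4-methoxybenzyl 2,4,6-trifluorobenzoate F2. Two further equivalents of 16 (DMF, −20 °C → rt) should displace the para and one ortho fluoride to give 4-methoxybenzyl 2-fluoro-4,6-bis[(4-methoxybenzyl)oxy]benzoate F3; any 2,6-disubstituted isomer would be removed by chromatography, and ester exchange with the alkoxide is degenerate. Saponification (KOH, THF–MeOH–H2O, 60 °C, then mild acidification) should give 2-fluoro-4,6-bis[(4-methoxybenzyl)oxy]benzoic acid F4. The neutral chlorinating agent 1-chloro-N,N,2-trimethylprop-1-en-1-amine (CH2Cl2, 0 °C) should convert it into 2-fluoro-4,6-bis[(4-methoxybenzyl)oxy]benzoyl chloride F5 without harming the PMB ethers. Acylation of enolate 13 with F5 under the conditions of step 5 should give 1-[3-(benzyloxy)-4-[(4-methoxybenzyl)oxy]phenyl]-3-[2-fluoro-4,6-bis[(4-methoxybenzyl)oxy]phenyl]-2-[(4-methoxybenzyl)oxy]propane-1,3-dione F6, whose enolate oxygen closes onto the one remaining ortho fluoride, still activated by the ketone, to give 17 directly.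

Step 8. Sulfation may be incomplete at the hindered, hydrogen-bonded O3 or may run on to O5, giving polyanion mixtures that are hard to separate. The fallback sets out from 18 and comes back at 19; it installs the sulfates as neutral diesters that can be chromatographed. 2,2,2-Trichloroethyl chlorosulfate (NEt3, DMAP, THF, 0 °C → rt) should convert 18 into 3'-O-benzylquercetin 3,4',7-tris(2,2,2-trichloroethyl sulfate) F7, which can be purified on silica. Reductive removal of the trichloroethyl groups (Zn, HCO2NH4, MeOH, rt) should give 3'-O-benzylquercetin 3,4',7-trisulfate tris(ammonium) salt F8. Reversed-phase chromatography in triethylammonium hydrogen carbonate buffer exchanges the counter-ion and delivers 19 for step 9.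

**Further compounds**
F1 | step 5 | 1-[3-(benzyloxy)-4-[(4-methoxybenzyl)oxy]phenyl]-3-hydroxy-2-[(4-methoxybenzyl)oxy]-3-(2,4,6-trifluorophenyl)propan-1-one (mixture of diastereomers, racemic) | O=C(c1ccc(OCc2ccc(OC)cc2)c(OCc2ccccc2)c1)C(OCc1ccc(OC)cc1)C(O)c1c(F)cc(F)cc1F
F2 | step 6 | 4-methoxybenzyl 2,4,6-trifluorobenzoate | COc1ccc(COC(=O)c2c(F)cc(F)cc2F)cc1
F3 | step 6 | 4-methoxybenzyl 2-fluoro-4,6-bis[(4-methoxybenzyl)oxy]benzoate | COc1ccc(COC(=O)c2c(F)cc(OCc3ccc(OC)cc3)cc2OCc2ccc(OC)cc2)cc1
F4 | step 6 | 2-fluoro-4,6-bis[(4-methoxybenzyl)oxy]benzoic acid | OC(=O)c1c(F)cc(OCc2ccc(OC)cc2)cc1OCc1ccc(OC)cc1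
F5 | step 6 | 2-fluoro-4,6-bis[(4-methoxybenzyl)oxy]benzoyl chloride | O=C(Cl)c1c(F)cc(OCc2ccc(OC)cc2)cc1OCc1ccc(OC)cc1
F6 | step 6 | 1-[3-(benzyloxy)-4-[(4-methoxybenzyl)oxy]phenyl]-3-[2-fluoro-4,6-bis[(4-methoxybenzyl)oxy]phenyl]-2-[(4-methoxybenzyl)oxy]propane-1,3-dione (formed in the flask, C2 configuration not defined) | O=C(c1c(F)cc(OCc2ccc(OC)cc2)cc1OCc1ccc(OC)cc1)C(OCc1ccc(OC)cc1)C(=O)c1ccc(OCc2ccc(OC)cc2)c(OCc2ccccc2)c1
F7 | step 8 | 3'-O-benzylquercetin 3,4',7-tris(2,2,2-trichloroethyl sulfate) | O=c1c(OS(=O)(=O)OCC(Cl)(Cl)Cl)c(-c2ccc(OS(=O)(=O)OCC(Cl)(Cl)Cl)c(OCc3ccccc3)c2)oc2cc(OS(=O)(=O)OCC(Cl)(Cl)Cl)cc(O)c12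
F8 | step 8 | 3'-O-benzylquercetin 3,4',7-trisulfate tris(ammonium) salt | O=c1c(OS(=O)(=O)[O-])c(-c2ccc(OS(=O)(=O)[O-])c(OCc3ccccc3)c2)oc2cc(OS(=O)(=O)[O-])cc(O)c12.[NH4+].[NH4+].[NH4+]
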